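The earlier runs and the new flask were generated by integration on assumed constants; noise was put on by code.

A curve that flattens far below the charge tempts one to say that the flask has stopped, yet a plateau does not tell where the molecules went.

| flask | starting material | coupling partner | time |
|---|---|---|---|
| dawn | 0.120 M | 0.132 M |  |
| midnight | 0.120 M | 0.200 M |  |
| spring | 0.0600 M | 0.132 M |  |
| noon | 0.360 M | 0.0660 M | 64 min |

| dawn run: time / min | dawn run: [product] / M | midnight run: time / min | midnight run: [product] / M | spring run: time / min | spring run: [product] / M |
|---|---|---|---|---|---|
| 4.9 | 0.0064 | 4.9 | 0.0095 | 4.9 | 0.0033 |
| 15 | 0.0162 | 15 | 0.0215 | 15 | 0.0089 |
| 28 | 0.0221 | 28 | 0.0307 | 28 | 0.0116 |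
| 45 | 0.0259 | 45 | 0.0361 | 45 | 0.0136 |
| 64 | 0.0272 | 64 | 0.0380 | 64 | 0.0149 |

(scatter of a reading: 4 × 10⁻⁴ M)

- Overall: starting material + coupling partner -> product.
- Constant volume, constant temperature.
- A reading of a species includes what of it is bound.
- An order is taken over about fifteen percent of the charge, up and down.

- reaction order in [coupling partner] at the outset, round the charge of the dawn run, defined at two percent of the starting material turned into product
- reaction order in [starting material] at the outset, round the charge of the dawn run, defined at two percent of the starting material turned into product (one fixed amount of product, the same in the runs compared)
- product in the noon run at 64 min, as a share of the starting material charged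

Follow one molecule of coupling partner in the dawn run and suppose a fork: it ends in product, or it goes elsewhere. The tally at 64 min gives its odds, product made over coupling partner not turned into product, a reading of 0.260. If the other branch needs no starting material and the product branch is first order in it, these odds grow about in step with the starting material charged, so the useful quantity is the fork pull, the odds per unit of starting material charged, 2.16 M⁻¹. The spring run, with the same coupling partner and half the starting material, reads odds of 0.127, half those of the dawn run.

Now turn the question round. In the noon run the coupling partner is the limiting reagent, so the ceiling is 18.3 % of the starting material charged. Reaching it would take every molecule of coupling partner to end in product. My reckoning assumes that the pull does not depend on the coupling partner charge, and it gives noon odds of 0.779, below even. That makes 0.0289 M of product, or 8.03 % of the starting material charged.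

The forecast, saying “I favour equilibrium”, gives orders of 1.05 in coupling partner and 1.05 in starting material, and 8.9 % for noon, higher than my figure.

The noon run gives 8.66 % of its starting material charged as product at 64 min. Round the charge of the dawn run, the orders at the outset are 0.91 in coupling partner and 0.93 in starting material.

    starting material ⇌ intermediate, settled at all times (0.04480)
    intermediate + coupling partner → product (3.558 M⁻¹ min⁻¹)
    coupling partner → lost reagent (0.05388 min⁻¹)
    starting material + coupling partner ⇌ idle substrate-reagent adduct, settled at all times (2.380 M⁻¹)

Turning coupling partner into lost reagent moves the readings by 45 times the scatter, root mean square. The noon result means odds of 0.895, a pull of 2.49 M⁻¹ against the dawn run's 2.16 M⁻¹. Carried to the midnight run, the dawn pull gives 0.0412 M of product at 64 min, against a reading of 0.0380 M.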